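**Small charge.** A free catalyst charge of 100 µM stands far below the 10 mM of substrate, so the catalyst has to turn over many times, and by the candidate steps each turn costs one partner. The north-east run is the flask asked about, followed so far; the south run was made earlier.

| setting | north-east | south | flask |
|---|---|---|---|
| substrate | 10 mM | 10 mM | 10 mM |
| partner | 10.5 mM | 10.5 mM | 10.5 mM |
| protic impurity | 10 mM | 6.7 mM | 10.0 mM |
| free catalyst | 100 µM | 100 µM | 100 µM |
| temperature | 40 °C | 25 °C | 40 °C |
| remark | the very flask that is asked about, followed so far | run made earlier |  |
| time |  |  | 20 h |

| run | time / h | product / % | substrate / % |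
|---|---|---|---|
| north-east | 1.33 | 41 | 59 |
| north-east | 2.00 | 47 | 54 |
| north-east | 3.00 | 48 | 53 |
| north-east | 5.00 | 47 | 51 |
| north-east | 6.00 | 46 | 54 |
| north-east | 10.0 | 46 | 52 |
| north-east | 15.0 | 47 | 52 |
| south | 2.00 | 37 | 62 |
| south | 4.00 | 60 | 44 |
| south | 8.00 | 67 | 34 |
| south | 12.0 | 68 | 31 |
| south | 15.0 | 69 | 30 |
| south | 25.0 | 67 | 31 |
| south | 30.0 | 70 | 31 |

(scatter of a reading: 1.5 percentage points)

- product that was removed still counts
- candidate steps: partner + free catalyst <-> catalyst intermediate A; catalyst intermediate A -> released group + catalyst intermediate B; substrate + catalyst intermediate B <-> catalyst intermediate C; catalyst intermediate C -> free catalyst + product; partner + protic impurity -> quenched reagent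
- additions bring no volume worth counting

- Wednesday's: at 20 h raise the temperature by 15 K, then wait 20 h
- Tuesday's: at 20 h take out 90% of the product then present, then wait 20 h
- Thursday's: at 20 h add free catalyst, 100% of the amount charged, then wait 20 h
- Friday's: change nothing and wait 20 h more
- Saturday's: at 20 h add partner, 100% of the amount charged, then wait 20 h

- product, in percent of the substrate first charged, at 20 h
- what to do for the largest gain in product; "none" if nothing gains more than 2 percentage points (Wednesday's / Tuesday's / Thursday's / Friday's / Saturday's / none)
- product present, with what was taken out counted in, in percent of the substrate first charged, after Tuesday's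
- product present, with what was taken out counted in, in percent of the substrate first charged, after Thursday's

**Two readings.** North-east product stays flat from 3.00 h on and averages 46.8% there. Substrate over the same readings averages 52.4%, so 47.6% has left it. These are separate measurements, and they differ by less than the scatter of one reading, so I trust 47.2%.

**Partner share.** The north-east flask reads 45.0% for the partner share, product formed per partner charged. The other 5.78 mM of partner went elsewhere, and the 10 mM of protic impurity can take it. Quenching and catalyst binding are each first order in partner, so at one moment their ratio holds impurity against free catalyst, with no partner in it. As impurity falls, that ratio tilts towards the catalyst, and the share read on the north-east flask has this drift in it.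

**A false way.** The south run reads a share of 65.0%. Carried to the asked flask it gives 68.2%, which parts from the readings. This way cheats: south held 6.7 mM of impurity at 25 °C, so a share belongs to its impurity charge and temperature.

**My reckoning.** I commit to 47.2% at 20 h. If the flat line means partner has stopped feeding the cycle, then waiting, heat, removing product and adding catalyst each leave the flask at 47.2%. A second charge of partner at the same share adds 47 percentage points, so I choose Saturday's.

**The check.** The forecast gives 47%, Saturday's, 47% after Tuesday's and 47% after Thursday's, holding that “the stall looks like exhausted partner”. The flask gives 48.4%, against 47.2% from my share, with 48.4% after Tuesday's and 48.4% after Thursday's. Saturday's gains 52 points, and waiting gains 0 points.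

    partner + free catalyst ⇌ catalyst intermediate A (K = 170 L mol⁻¹, k = 3.60 L mol⁻¹ s⁻¹, Ea = 37.0 kJ mol⁻¹, ΔH = −50.0 kJ mol⁻¹)
    catalyst intermediate A → released group + catalyst intermediate B (k = 1.90 s⁻¹, Ea = 69.0 kJ mol⁻¹)
    substrate + catalyst intermediate B ⇌ catalyst intermediate C (K = 120 L mol⁻¹, k = 4.70 L mol⁻¹ s⁻¹, Ea = 60.0 kJ mol⁻¹, ΔH = −44.0 kJ mol⁻¹)
    catalyst intermediate C → free catalyst + product (k = 0.280 s⁻¹, Ea = 77.0 kJ mol⁻¹)
    partner + protic impurity → quenched reagent (k = 0.0400 L mol⁻¹ s⁻¹, Ea = 70.0 kJ mol⁻¹)
    (constants at 40 °C)

**One reason.** At 20.0 h the flask holds 0% of its partner, the limiting reagent, beside 51.6% of its substrate. The run without quenching reaches 100% instead of 48.4%, so quenching of partner by impurity is the main reason for the stop. In that same run Saturday's brings 0 points, against 52 points with quenching, which is the change that would make Saturday's the wrong choice.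

**Second flask.** With 6.3 mM of partner and the other charges held, the share 45.0% gives 28.4% of product. The neighbour flask gives 28.6%.

The data are simulated for substances that don't exist; the scatter is artificial.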